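## Retrosynthetic overview

1. The ester between the C1 carboxyl carbon of ring A and O4 of ring B is cut first. Ring A arrives as the pentafluorophenyl ester 15 and rings B, C and D as the tridepside phenol 32. The triethylsilyl ether on the C1 oxygen and the tert-butyl ester on ring D are removed last.
2. Feature used: the quaternary carbinol carbon C1 of ring A is bonded to two carbons of carboxyl oxidation level, the exocyclic ester carbon and the ring enol-ether carbon C2. Cutting C2–C3 therefore uncovers an achiral 2-alkenyl-2-silyloxymalonate (12) whose two active esters are enantiotopic.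
3. Ring A is the only ring that is built. The ethyl ketone carbon C3 of 12 attacks one of the two esters in a ligand-controlled Dieckmann closure, which fixes C1. The ester that is spared stays activated for the union with ring B.
4. Compound 12 comes from diallyl ketomalonate by ethynyl addition, O-silylation, acylation and syn-methylcupration, which sets the (Z)-alkene. The allyl esters are then exchanged for C6F5 esters without any base.
5. Rings B, C and D are bought as arenes (4,5-dimethylresorcinol for B and D, methyl atratate for C). They are joined by carbodiimide esterification, D with C first and then B.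

Key step: step 7

Numbering: in ring A, C1 is the carbinol carbon, C2 the OMe carbon, C3 a C-methyl, C4 the ketone, C5 the CH and C6 a C-methyl. Rings B, C and D use benzoate numbering, with C1 as the carboxyl-bearing carbon.

Assumption: the sense of induction of the magnesium–bis(oxazoline) complex cannot be predicted with certainty. The two ligand enantiomers are equally available, and the one that favours the (R) product is chosen by trial.

## Route

### Ring A (steps 1–8)

Step 1
Reactants: 1 disodium mesoxalate monohydrate (disodium 2,2-dihydroxypropanedioate)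
Product: 3 diallyl ketomalonate (diallyl 2-oxopropanedioate), via diallyl dihydroxymalonate 2 (not isolated)
Conditions: allyl bromide (3 equiv), Bu4NBr (10 mol %), DMF, 45 °C; extractive work-up; toluene, Dean–Stark, reflux
Reagents that add atoms: allyl bromide, C=CCBr
Why: SN2 O-alkylation of the dicarboxylate should give the diallyl ester as its gem-diol, and azeotropic drying frees the central ketone as is usual for ketomalonate hydrates; allyl esters are chosen because they can later be removed without base.

Step 2
Reactants: 3 diallyl ketomalonate; 4 ethynylmagnesium bromide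
Product: 5 diallyl 2-ethynyl-2-hydroxymalonate
Conditions: THF, −78 °C; sat. aq. NH4Cl
Reagents that add atoms: none
Why: Grignard 1,2-addition, in which the central carbonyl of the vicinal tricarbonyl is far more electrophilic than the flanking esters, so one equivalent at low temperature should add there only; the new carbinol carbon (future C1) is still prochiral.

Step 3
Reactants: 5 diallyl 2-ethynyl-2-hydroxymalonate
Product: 6 diallyl 2-ethynyl-2-(triethylsilyloxy)malonate
Conditions: Et3SiOTf, 2,6-lutidine, CH2Cl2, 0 °C
Reagents that add atoms: triethylsilyl trifluoromethanesulfonate, CC[Si](CC)(CC)OS(=O)(=O)C(F)(F)F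
Why: Silyl triflate silylation of a hindered tertiary alcohol; capping the oxygen before the ketone is present rules out lactol formation with the later (Z)-enone and acylation of the hydroxyl by the active esters.

Step 4
Reactants: 6 diallyl 2-ethynyl-2-(triethylsilyloxy)malonate; 7 N-methoxy-N-methylpropanamide
Product: 9 diallyl 2-(3-oxopent-1-yn-1-yl)-2-(triethylsilyloxy)malonate, via lithium acetylide 8 (not isolated)
Conditions: LiN(SiMe3)2, THF, −78 °C; then 7, −78 → −20 °C; inverse quench into cold 0.5 M HCl
Reagents that add atoms: none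
Why: Weinreb ketone synthesis, in which the alkyne C–H (acidified by three electron-withdrawing groups on the neighbouring carbon) is lithiated without harm to the hindered non-enolisable esters, the chelated tetrahedral adduct prevents over-addition, and the acidic inverse quench keeps the released amine from adding to the ynone.

Step 5
Reactants: 9 diallyl 2-(3-oxopent-1-yn-1-yl)-2-(triethylsilyloxy)malonate
Product: 10 diallyl 2-[(Z)-4-oxohex-2-en-2-yl]-2-(triethylsilyloxy)malonate
Conditions: Me2CuLi (1.3 equiv, from CuI and MeLi), Et2O/THF, −78 °C; AcOH in THF at −78 °C; aqueous work-up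
Reagents that add atoms: lithium dimethylcuprate, [Li+].C[Cu-]C
Why: Conjugate syn-carbocupration of an ynone puts the new methyl group and the incoming proton on the same side, and kinetic protonation of any allenolate from the side of the small methyl group leads to the same result, so the propanoyl group and the malonate carbon should end up cis, that is (Z).

Step 6
Reactants: 10 diallyl 2-[(Z)-4-oxohex-2-en-2-yl]-2-(triethylsilyloxy)malonate
Product: 12 bis(pentafluorophenyl) 2-[(Z)-4-oxohex-2-en-2-yl]-2-(triethylsilyloxy)malonate, via disodium malonate salt 11 (not isolated)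
Conditions: Pd(PPh3)4 (5 mol %), TolSO2Na (2.1 equiv), THF/MeOH, rt; evaporate, toluene chase; C6F5OC(O)CF3 (3 equiv), pyridine (0.2 equiv), CH2Cl2/DMF, 0 °C → rt
Reagents that add atoms: pentafluorophenyl trifluoroacetate, O=C(Oc1c(F)c(F)c(F)c(F)c1F)C(F)(F)F; sodium p-toluenesulfinate (sodium ions of 11 only), Cc1ccc(cc1)S(=O)[O-].[Na+]
Why: Tsuji–Trost-type deallylation by zerovalent palladium with irreversible capture of the allyl groups as a sulfone is neutral, so no hydroxide meets the enolisable (Z)-enone (no racemic ring closure, no Z to E drift) and the malonic acid is never set free, and the dicarboxylate is then converted by acyl exchange through the mixed trifluoroacetic anhydride into the bis(active ester).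

Step 7
Reactants: 12 bis(pentafluorophenyl) 2-[(Z)-4-oxohex-2-en-2-yl]-2-(triethylsilyloxy)malonate
Product: 13 pentafluorophenyl (1R)-2-hydroxy-3,6-dimethyl-4-oxo-1-(triethylsilyloxy)cyclohexa-2,5-diene-1-carboxylate (ring A enol-dione)
Conditions: Mg(NTf2)2 (2.2 equiv), Ph-box [2,2'-(propane-2,2-diyl)bis(4-phenyl-4,5-dihydrooxazole), 2.4 equiv, enantiomer as required for (1R)-13], i-Pr2NEt (3 equiv), 4 Å MS, CH2Cl2, −40 °C; cold 0.5 M HCl
Reagents that add atoms: none
Why: Proposed new method: one ligand-bound divalent magnesium centre chelates the two malonate carbonyls of 12 while a second one acidifies the ketone, i-Pr2NEt removes an alpha-prime proton, the enolate carbon (future C3) adds to one pentafluorophenyl ester carbonyl (future C2), and loss of pentafluorophenoxide followed by deprotonation of the new 1,3-dione makes the C2–C3 bond irreversible. The closest known reactions are the soft-enolisation acylation of ketones with pentafluorophenyl esters under MgBr2·OEt2 and i-Pr2NEt, the Dieckmann condensation, and the catalytic or enzymatic desymmetrisation of prochiral disubstituted malonates. Ring A closes in the 6-(enolendo)-exo-trig mode, made possible by the (Z)-alkene, which holds C3 within bonding distance of both ester carbons. C1 is the only new stereocentre and is controlled by the twofold-symmetric ligand: the tethered enolate can reach the chelate ring only from the face that carries the alkenyl group, on that face a ligand phenyl group screens one of the two carbonyls, and the two ways of binding the substrate are equivalent through the ligand axis, so a single enantiotopic ester is open. The step needs alpha-prime over gamma deprotonation, which is secured because only the alpha-prime enolate can close a ring, gamma deprotonation is reversible, and the non-nucleophilic NTf2 counter-ion gives no addition–elimination path for Z to E leakage. It also needs C- over O-acylation, which the covalent Mg–O bond favours, and any enol lactone would be reopened by pentafluorophenoxide whereas the C-acylated product is drained off as its enolate.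

Step 8
Reactants: 13 ring A enol-dione pentafluorophenyl ester
Product: 15 pentafluorophenyl (1R)-2-methoxy-3,6-dimethyl-4-oxo-1-(triethylsilyloxy)cyclohexa-2,5-diene-1-carboxylate, via 4-O-triisopropylsilyl dienone 14 (not isolated)
Conditions: i-Pr3SiOTf (1.05 equiv), 2,6-di-tert-butyl-4-methylpyridine (2.5 equiv), CH2Cl2, −78 → 0 °C; then MeOTf (3 equiv), 0 °C → rt; sat. aq. NaHCO3
Reagents that add atoms: methyl trifluoromethanesulfonate, COS(=O)(=O)C(F)(F)F; triisopropylsilyl trifluoromethanesulfonate (silyl group of 14 only), CC(C)[Si](C(C)C)(C(C)C)OS(=O)(=O)C(F)(F)F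
Why: Proposed new method: direct O-methylation of the unsymmetrical vinylogous acid would favour the open C4 oxygen, so that oxygen is first capped by the bulky silyl triflate (the C2 oxygen is walled in by C1 and the C3 methyl), which leaves the C2 carbonyl oxygen as the only nucleophilic site; methyl triflate alkylates it to a 2-methoxy-4-silyloxycyclohexadienyl cation, and loss of the silyl group to triflate or to water at the less hindered C4 end on quenching unveils the C4 ketone with the methyl ether at C2; the closest known reactions are the carbonyl-O-alkylation of vinylogous esters and amides by methyl triflate or oxonium salts and the preparation of 2-methoxy-4-pyranones from 4-hydroxy-2-pyranones with hard methylating agents; C1 is not touched.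

### Rings B, C and D (steps 9–22)

Step 9
Reactants: 16 4,5-dimethylresorcinol
Product: 18 2,4-dihydroxy-5,6-dimethylbenzaldehyde, via aryl iminium chloride 17 (not isolated)
Conditions: POCl3, DMF, 0 °C → rt; then H2O, 50 °C
Reagents that add atoms: N,N-dimethylformamide, CN(C)C=O; water, O
Why: Vilsmeier–Haack formylation should go para to one hydroxyl and ortho to the other (C6 of the resorcinol), as it does with orcinol, and not into the crowded position between the two hydroxyls.

Step 10
Reactants: 18 2,4-dihydroxy-5,6-dimethylbenzaldehyde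
Product: 19 4-(benzyloxy)-2-hydroxy-5,6-dimethylbenzaldehyde
Conditions: BnBr (1.05 equiv), K2CO3 (1.1 equiv), acetone, 50 °C
Reagents that add atoms: benzyl bromide, BrCc1ccccc1
Why: Williamson etherification, in which the 2-OH is tied up in a hydrogen bond to the aldehyde, so one equivalent of benzyl bromide should alkylate the more acidic free 4-OH.

Step 11
Reactants: 19 4-(benzyloxy)-2-hydroxy-5,6-dimethylbenzaldehyde
Product: 20 4-(benzyloxy)-2-methoxy-5,6-dimethylbenzaldehyde
Conditions: MeI (2 equiv), K2CO3, DMF, 40 °C
Reagents that add atoms: iodomethane, CI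
Why: Williamson methylation of the remaining chelated phenol in a dipolar solvent installs the ring D methyl ether.

Step 12
Reactants: 20 4-(benzyloxy)-2-methoxy-5,6-dimethylbenzaldehyde
Product: 21 4-(benzyloxy)-2-methoxy-5,6-dimethylbenzoic acid
Conditions: NaClO2, NaH2PO4, 2-methyl-2-butene, t-BuOH/THF/H2O, rt
Reagents that add atoms: sodium chlorite, [Na+].[O-]Cl=O
Why: Pinnick oxidation converts even hindered aromatic aldehydes into acids, and the alkene traps hypochlorous acid so that the electron-rich ring is not chlorinated.

Step 13
Reactants: 21 4-(benzyloxy)-2-methoxy-5,6-dimethylbenzoic acid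
Product: 22 tert-butyl 4-(benzyloxy)-2-methoxy-5,6-dimethylbenzoate
Conditions: tert-butyl 2,2,2-trichloroacetimidate (2.5 equiv), CH2Cl2/cyclohexane, rt
Reagents that add atoms: tert-butyl 2,2,2-trichloroacetimidate, CC(C)(C)OC(=N)C(Cl)(Cl)Cl
Why: Imidate tert-butylation goes through attack of the carboxylate oxygen on a tert-butyl cation equivalent, so the two ortho substituents that block the acyl carbon do not matter.

Step 14
Reactants: 22 tert-butyl 4-(benzyloxy)-2-methoxy-5,6-dimethylbenzoate
Product: 23 tert-butyl 4-hydroxy-2-methoxy-5,6-dimethylbenzoate (ring D phenol)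
Conditions: H2 (1 atm), Pd/C (10 wt %), EtOAc, rt
Reagents that add atoms: none
Why: Catalytic hydrogenolysis of the benzyl aryl ether leaves the tert-butyl ester and the methyl ether untouched.

Step 15
Reactants: 24 methyl 2,4-dihydroxy-3,6-dimethylbenzoate (methyl atratate)
Product: 25 methyl 4-(benzyloxy)-2-hydroxy-3,6-dimethylbenzoate
Conditions: BnBr (1.05 equiv), K2CO3 (1.1 equiv), acetone, reflux
Reagents that add atoms: benzyl bromide, BrCc1ccccc1
Why: Williamson etherification selective for the 4-OH, because the 2-OH is hydrogen-bonded to the ester carbonyl and flanked on both sides.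

Step 16
Reactants: 25 methyl 4-(benzyloxy)-2-hydroxy-3,6-dimethylbenzoate
Product: 26 4-(benzyloxy)-2-hydroxy-3,6-dimethylbenzoic acid (ring C acid)
Conditions: KOH, DMSO/H2O, 90 °C; then cold dilute HCl, 0 °C
Reagents that add atoms: potassium hydroxide, [K+].[OH-]
Why: Saponification of the hindered benzoate with poorly solvated hydroxide in aqueous DMSO, with cold acidification to avoid decarboxylation of the electron-rich salicylic acid.

Step 17
Reactants: 26 ring C acid; 23 ring D phenol
Product: 27 tert-butyl 4-{[4-(benzyloxy)-2-hydroxy-3,6-dimethylbenzoyl]oxy}-2-methoxy-5,6-dimethylbenzoate (C–D depside benzyl ether)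
Conditions: DCC, DMAP (10 mol %), toluene/CH2Cl2, 0 °C → rt
Reagents that add atoms: none
Why: Steglich-type carbodiimide esterification, the standard depside coupling, in which the acid's own chelated and doubly flanked 2-OH does not compete with the ring D 4-OH, and the acid-free medium spares the tert-butyl ester.

Step 18
Reactants: 27 C–D depside benzyl ether
Product: 28 tert-butyl 4-[(2,4-dihydroxy-3,6-dimethylbenzoyl)oxy]-2-methoxy-5,6-dimethylbenzoate (C–D depside phenol)
Conditions: H2 (1 atm), Pd/C (10 wt %), EtOAc, rt
Reagents that add atoms: none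
Why: Catalytic hydrogenolysis frees the ring C 4-OH and is inert towards aryl and tert-butyl esters.

Step 19
Reactants: 19 4-(benzyloxy)-2-hydroxy-5,6-dimethylbenzaldehyde
Product: 29 4-(benzyloxy)-3-chloro-2-hydroxy-5,6-dimethylbenzaldehyde
Conditions: SO2Cl2 (1.05 equiv), CH2Cl2, 0 °C, dark
Reagents that add atoms: sulfuryl chloride, ClS(Cl)(=O)=O
Why: Electrophilic aromatic chlorination can only enter C3, the single free ring position, which is activated by the ortho hydroxyl and the ortho benzyloxy group.

Step 20
Reactants: 29 4-(benzyloxy)-3-chloro-2-hydroxy-5,6-dimethylbenzaldehyde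
Product: 30 4-(benzyloxy)-3-chloro-2-hydroxy-5,6-dimethylbenzoic acid (ring B acid)
Conditions: NaClO2, NaH2PO4, 2-methyl-2-butene, t-BuOH/THF/H2O, rt
Reagents that add atoms: sodium chlorite, [Na+].[O-]Cl=O
Why: Pinnick oxidation tolerates the free chelated phenol, and the fully substituted ring offers no site for stray chlorination.

Step 21
Reactants: 30 ring B acid; 28 C–D depside phenol
Product: 31 B–C–D tridepside benzyl ether (tert-butyl ester)
Conditions: DCC, DMAP (10 mol %), toluene/CH2Cl2, 0 °C → rt
Reagents that add atoms: none
Why: Steglich-type esterification at the ring C 4-OH, since the 2-OH groups of rings B and C are hydrogen-bonded to their ester or acid carbonyls, are flanked on both sides, and should stay unacylated.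

Step 22
Reactants: 31 B–C–D tridepside benzyl ether
Product: 32 B–C–D tridepside phenol (ring B 4-OH free, tert-butyl ester on ring D)
Conditions: H2 (1 atm), Pd/C (5 wt %), EtOAc, no base, rt, stopped after one equivalent of H2
Reagents that add atoms: none
Why: Catalytic hydrogenolysis of the benzyl ether is faster than hydrodechlorination of an electron-rich aryl chloride in a neutral medium without base.

### Union and deprotection (steps 23–25)

Step 23
Reactants: 15 ring A methyl ether pentafluorophenyl ester; 32 B–C–D tridepside phenol
Product: 33 fully protected target (C1 triethylsilyl ether, ring D tert-butyl ester)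
Conditions: 15 (1.2 equiv), i-Pr2NEt (1.1 equiv), DMAP (20 mol %), MeCN/CH2Cl2, 0 °C → rt
Reagents that add atoms: none
Why: Acyl transfer from an active ester to a phenoxide under nucleophilic catalysis, in which the ring B 4-OH (para to the ester carbonyl, ortho to chlorine) is the most acidic hydroxyl and the only one not locked in a hydrogen bond, its phenoxide is more basic than pentafluorophenoxide so the exchange is downhill, the decarboxylation-prone quinol acid is never formed, and C1 has no path to epimerise.

Step 24
Reactants: 33 fully protected target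
Product: 34 target tert-butyl ester (C1–OH free)
Conditions: HF·pyridine, pyridine/THF, 0 °C → rt, plastic vessel
Reagents that add atoms: none
Why: Fluoride-driven Si–O cleavage under mildly acidic buffered conditions leaves the three aryl esters, the tert-butyl ester and the vinylogous methyl ester intact.

Step 25
Reactants: 34 target tert-butyl ester
Product: 35 CNP0248758.1, (R) at C1 of ring A
Conditions: CF3CO2H/CH2Cl2 (1:3), 0 °C → rt
Reagents that add atoms: none
Why: Acidolysis of the tert-butyl ester by loss of isobutene frees the ring D acid, the depside esters are stable to anhydrous acid, and ring A has no aromatic outlet for a dienone–phenol shift because both carbons next to C1 are fully substituted.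

## Compound list

1 | disodium mesoxalate monohydrate (disodium 2,2-dihydroxypropanedioate) | [Na+].[Na+].[O-]C(=O)C(O)(O)C([O-])=O | starting material
2 | diallyl 2,2-dihydroxymalonate | C=CCOC(=O)C(O)(O)C(=O)OCC=C | intermediate
3 | diallyl ketomalonate | C=CCOC(=O)C(=O)C(=O)OCC=C | intermediate
4 | ethynylmagnesium bromide | C#C[Mg]Br | starting material
5 | diallyl 2-ethynyl-2-hydroxymalonate | C#CC(O)(C(=O)OCC=C)C(=O)OCC=C | intermediate
6 | diallyl 2-ethynyl-2-(triethylsilyloxy)malonate | C#CC(O[Si](CC)(CC)CC)(C(=O)OCC=C)C(=O)OCC=C | intermediate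
7 | N-methoxy-N-methylpropanamide | CCC(=O)N(C)OC | starting material
8 | lithium acetylide of 6 | [Li]C#CC(O[Si](CC)(CC)CC)(C(=O)OCC=C)C(=O)OCC=C | intermediate
9 | diallyl 2-(3-oxopent-1-yn-1-yl)-2-(triethylsilyloxy)malonate | CCC(=O)C#CC(O[Si](CC)(CC)CC)(C(=O)OCC=C)C(=O)OCC=C | intermediate
10 | diallyl 2-[(Z)-4-oxohex-2-en-2-yl]-2-(triethylsilyloxy)malonate | CCC(=O)/C=C(/C)C(O[Si](CC)(CC)CC)(C(=O)OCC=C)C(=O)OCC=C | intermediate
11 | disodium 2-[(Z)-4-oxohex-2-en-2-yl]-2-(triethylsilyloxy)malonate | CCC(=O)/C=C(/C)C(O[Si](CC)(CC)CC)(C(=O)[O-])C(=O)[O-].[Na+].[Na+] | intermediate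
12 | bis(pentafluorophenyl) 2-[(Z)-4-oxohex-2-en-2-yl]-2-(triethylsilyloxy)malonate | CCC(=O)/C=C(/C)C(O[Si](CC)(CC)CC)(C(=O)Oc1c(F)c(F)c(F)c(F)c1F)C(=O)Oc1c(F)c(F)c(F)c(F)c1F | intermediate
13 | pentafluorophenyl (1R)-2-hydroxy-3,6-dimethyl-4-oxo-1-(triethylsilyloxy)cyclohexa-2,5-diene-1-carboxylate | OC1=C(C)C(=O)C=C(C)[C@]1(O[Si](CC)(CC)CC)C(=O)Oc1c(F)c(F)c(F)c(F)c1F | intermediate
14 | pentafluorophenyl (1R)-3,6-dimethyl-2-oxo-1-(triethylsilyloxy)-4-(triisopropylsilyloxy)cyclohexa-3,5-diene-1-carboxylate | O=C1C(C)=C(O[Si](C(C)C)(C(C)C)C(C)C)C=C(C)[C@]1(O[Si](CC)(CC)CC)C(=O)Oc1c(F)c(F)c(F)c(F)c1F | intermediate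
15 | pentafluorophenyl (1R)-2-methoxy-3,6-dimethyl-4-oxo-1-(triethylsilyloxy)cyclohexa-2,5-diene-1-carboxylate | COC1=C(C)C(=O)C=C(C)[C@]1(O[Si](CC)(CC)CC)C(=O)Oc1c(F)c(F)c(F)c(F)c1F | intermediate
16 | 4,5-dimethylresorcinol | Cc1cc(O)cc(O)c1C | starting material
17 | (2,4-dihydroxy-5,6-dimethylbenzylidene)dimethyliminium chloride | C[N+](C)=Cc1c(O)cc(O)c(C)c1C.[Cl-] | intermediate
18 | 2,4-dihydroxy-5,6-dimethylbenzaldehyde | Oc1cc(O)c(C=O)c(C)c1C | intermediate
19 | 4-(benzyloxy)-2-hydroxy-5,6-dimethylbenzaldehyde | O(Cc1ccccc1)c1cc(O)c(C=O)c(C)c1C | intermediate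
20 | 4-(benzyloxy)-2-methoxy-5,6-dimethylbenzaldehyde | O(Cc1ccccc1)c1cc(OC)c(C=O)c(C)c1C | intermediate
21 | 4-(benzyloxy)-2-methoxy-5,6-dimethylbenzoic acid | O(Cc1ccccc1)c1cc(OC)c(C(=O)O)c(C)c1C | intermediate
22 | tert-butyl 4-(benzyloxy)-2-methoxy-5,6-dimethylbenzoate | O(Cc1ccccc1)c1cc(OC)c(C(=O)OC(C)(C)C)c(C)c1C | intermediate
23 | tert-butyl 4-hydroxy-2-methoxy-5,6-dimethylbenzoate | Oc1cc(OC)c(C(=O)OC(C)(C)C)c(C)c1C | intermediate
24 | methyl 2,4-dihydroxy-3,6-dimethylbenzoate (methyl atratate) | COC(=O)c1c(C)cc(O)c(C)c1O | starting material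
25 | methyl 4-(benzyloxy)-2-hydroxy-3,6-dimethylbenzoate | COC(=O)c1c(C)cc(OCc2ccccc2)c(C)c1O | intermediate
26 | 4-(benzyloxy)-2-hydroxy-3,6-dimethylbenzoic acid | OC(=O)c1c(C)cc(OCc2ccccc2)c(C)c1O | intermediate
27 | C–D depside benzyl ether | O(Cc1ccccc1)c1cc(C)c(C(=O)Oc2cc(OC)c(C(=O)OC(C)(C)C)c(C)c2C)c(O)c1C | intermediate
28 | C–D depside phenol | Oc1cc(C)c(C(=O)Oc2cc(OC)c(C(=O)OC(C)(C)C)c(C)c2C)c(O)c1C | intermediate
29 | 4-(benzyloxy)-3-chloro-2-hydroxy-5,6-dimethylbenzaldehyde | O(Cc1ccccc1)c1c(C)c(C)c(C=O)c(O)c1Cl | intermediate
30 | 4-(benzyloxy)-3-chloro-2-hydroxy-5,6-dimethylbenzoic acid | O(Cc1ccccc1)c1c(C)c(C)c(C(=O)O)c(O)c1Cl | intermediate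
31 | B–C–D tridepside benzyl ether | O(Cc1ccccc1)c1c(C)c(C)c(C(=O)Oc2cc(C)c(C(=O)Oc3cc(OC)c(C(=O)OC(C)(C)C)c(C)c3C)c(O)c2C)c(O)c1Cl | intermediate
32 | B–C–D tridepside phenol | Oc1c(C)c(C)c(C(=O)Oc2cc(C)c(C(=O)Oc3cc(OC)c(C(=O)OC(C)(C)C)c(C)c3C)c(O)c2C)c(O)c1Cl | intermediate
33 | fully protected target (C1 triethylsilyl ether, ring D tert-butyl ester), (R) | COC1=C(C)C(=O)C=C(C)[C@]1(O[Si](CC)(CC)CC)C(=O)Oc1c(C)c(C)c(C(=O)Oc2cc(C)c(C(=O)Oc3cc(OC)c(C(=O)OC(C)(C)C)c(C)c3C)c(O)c2C)c(O)c1Cl | intermediate
34 | target tert-butyl ester, (R) | COC1=C(C)C(=O)C=C(C)[C@]1(O)C(=O)Oc1c(C)c(C)c(C(=O)Oc2cc(C)c(C(=O)Oc3cc(OC)c(C(=O)OC(C)(C)C)c(C)c3C)c(O)c2C)c(O)c1Cl | intermediate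
35 | CNP0248758.1, (R) at C1 of ring A | COC1=C(C)C(=O)C=C(C)[C@]1(O)C(=O)Oc1c(C)c(C)c(C(=O)Oc2cc(C)c(C(=O)Oc3cc(OC)c(C(=O)O)c(C)c3C)c(O)c2C)c(O)c1Cl | target

## Step count and risks

Total step count: 25.

Longest linear sequence: 13 steps (16 → 18 → 19 → 20 → 21 → 22 → 23 → 27 → 28 → 31 → 32 → 33 → 34 → 35). The ring A branch runs 11 steps from 1 to 35.

### Steps most likely to fail

**Step 7 (labelled).**
- What may go wrong:
  - Discrimination between the two enantiotopic esters may be too weak.
  - A ligand-free magnesium species may close the ring without stereocontrol.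
  - Gamma-deprotonation may drain the (Z)-enone into the (E)-isomer, which cannot cyclise.
  - O-acylation may compete with C-acylation.
- Fallback (known chemistry): this sets out from 12. The ring is closed without stereocontrol by the established soft-enolisation acylation (MgBr2·OEt2, i-Pr2NEt, CH2Cl2, 0 °C) to give racemic pentafluorophenyl 2-hydroxy-3,6-dimethyl-4-oxo-1-(triethylsilyloxy)cyclohexa-2,5-diene-1-carboxylate F1. The racemate is resolved by preparative chromatography on an immobilised amylose carbamate phase (hexane/EtOAc with a trace of AcOH). The (R)-enantiomer is 13, where the route is rejoined, and the (S)-enantiomer F2 is set aside.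

**Step 8 (labelled).**
- What may go wrong:
  - Methylation of the hindered, electron-poor C2 carbonyl oxygen may be sluggish.
  - The silyl group may scramble between the two oxygens.
  - The cationic intermediate may undergo a 1,2-shift or an aromatising loss of the C1 ester group.
- Fallback (known chemistry): this sets out from 13. Plain O-methylation of the vinylogous acid with ethereal diazomethane at 0 °C is accepted as unselective. It should give 15 together with the regioisomeric pentafluorophenyl (1R)-4-methoxy-3,6-dimethyl-2-oxo-1-(triethylsilyloxy)cyclohexa-3,5-diene-1-carboxylate F3. The two enol ethers are separated by chromatography, and the route is rejoined at 15.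

**Step 23.**
- What may go wrong:
  - Acyl transfer between a neopentyl-type active ester and a di-ortho-substituted phenoxide may be slow.
  - Aromatising loss of the carboxyl carbon from ring A, or acylation of a chelated 2-OH, may then take over.
- Fallback: this sets out from 15. The order of events is changed so that the shielding silyl group is gone before the union. HF·pyridine in THF at 0 °C gives pentafluorophenyl (1R)-1-hydroxy-2-methoxy-3,6-dimethyl-4-oxocyclohexa-2,5-diene-1-carboxylate F4. Its acyl carbon is far less screened, and its tertiary, electron-poor hydroxyl is too poor a nucleophile to self-acylate. F4 is then joined to 32 with i-Pr2NEt and DMAP, and the route is rejoined at 34.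

## Further compounds

F1 | step 7 | racemic pentafluorophenyl 2-hydroxy-3,6-dimethyl-4-oxo-1-(triethylsilyloxy)cyclohexa-2,5-diene-1-carboxylate | OC1=C(C)C(=O)C=C(C)C1(O[Si](CC)(CC)CC)C(=O)Oc1c(F)c(F)c(F)c(F)c1F
F2 | step 7 | pentafluorophenyl (1S)-2-hydroxy-3,6-dimethyl-4-oxo-1-(triethylsilyloxy)cyclohexa-2,5-diene-1-carboxylate | OC1=C(C)C(=O)C=C(C)[C@@]1(O[Si](CC)(CC)CC)C(=O)Oc1c(F)c(F)c(F)c(F)c1F
F3 | step 8 | pentafluorophenyl (1R)-4-methoxy-3,6-dimethyl-2-oxo-1-(triethylsilyloxy)cyclohexa-3,5-diene-1-carboxylate | O=C1C(C)=C(OC)C=C(C)[C@]1(O[Si](CC)(CC)CC)C(=O)Oc1c(F)c(F)c(F)c(F)c1F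
F4 | step 23 | pentafluorophenyl (1R)-1-hydroxy-2-methoxy-3,6-dimethyl-4-oxocyclohexa-2,5-diene-1-carboxylate | COC1=C(C)C(=O)C=C(C)[C@]1(O)C(=O)Oc1c(F)c(F)c(F)c(F)c1F
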